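The route rests on cutting C7–C8, the bond inside the C8(O)–C7–C11(=C13H2) homoallylic alcohol that joins the α-methylene-γ-butyrolactone to the ten-membered carbocycle. One BF3-promoted SE2′ addition of a 3-(stannylmethyl)butenolide to a tethered aldehyde makes this bond, closes the carbocycle across the cis-2,5-dihydrofuran, sets C7 and C8 and unveils the exocyclic methylene. The precursor is an open chain: a butenolide (C6, C7, C11, C12, C13–SnBu3) linked by the Z C4=C5 alkene to a cis-2,5-dihydrofuran with C3–H and quaternary C10, which carries the C9–C8 aldehyde. C3 is oxidised to the hemiketal only at the end.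

Key step: step 15

Remark: atoms are named by germacranolide locants throughout, also in open-chain intermediates (C1=C2 dihydrofuran alkene, C3, C4=C5 with methyl C15, C6 lactone O–CH, C7, C8, C9, C10 with methyl C14, C11=C13, C12 carbonyl); the anti course of the SN2′ reduction in step 8 is the working assumption.

Step 1
Reactants: 1 tert-butyl(but-3-yn-1-yloxy)dimethylsilane
Product: 3 tert-butyl{[(3E)-4-iodo-3-methylbut-3-en-1-yl]oxy}dimethylsilane, via alkenyldimethylalane 2 (not isolated)
Conditions: AlMe3 (2.5 equiv), Cp2ZrCl2 (0.25 equiv), CH2Cl2, 0 °C to rt; then I2, THF, −30 °C; aq. K2CO3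
Reagents that add atoms: trimethylaluminium, C[Al](C)C; iodine, II
Why: Zirconium-catalysed Negishi carboalumination adds methyl and aluminium syn across the terminal alkyne with methyl on the internal carbon, and iodinolysis of the C–Al bond with retention should give the E iodide that already carries C14 on C10.

Step 2
Reactants: 3 tert-butyl{[(3E)-4-iodo-3-methylbut-3-en-1-yl]oxy}dimethylsilane; 4 ethynylmagnesium bromide
Product: 6 tert-butyldimethyl{[(3E)-3-methylhex-3-en-5-yn-1-yl]oxy}silane, via ethynylzinc bromide 5 (not isolated)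
Conditions: 4, ZnBr2, THF, 0 °C; then 3, Pd(PPh3)4 (3 mol%), rt
Reagents that add atoms: none
Why: Negishi coupling of an alkynylzinc halide with an alkenyl iodide under zerovalent palladium catalysis proceeds with retention of the E geometry and gives the terminal enyne (C3≡C2–C1=C10) in one operation.

Step 3
Reactants: 6 tert-butyldimethyl{[(3E)-3-methylhex-3-en-5-yn-1-yl]oxy}silane
Product: 7 tert-butyl{2-[(2R,3R)-3-ethynyl-2-methyloxiran-2-yl]ethoxy}dimethylsilane
Conditions: D-fructose-derived Shi ketone (30 mol%), Oxone (KHSO5), K2CO3, Bu4NHSO4, MeCN–CH2(OMe)2–aq. Na2B4O7 buffer, 0 °C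
Reagents that add atoms: potassium peroxymonosulfate, [K+].[O-]S(=O)(=O)OO
Why: Shi asymmetric epoxidation of a trisubstituted conjugated enyne: the dioxirane from the D-fructose-derived ketone should attack, through the spiro transition state, the alkene face that leads to the (2R,3R)-oxirane, which sets C10 and the C1 centre that later steers C3, while the alkyne is left untouched.

Step 4
Reactants: 8 prop-2-enal (acrolein); 9 prop-1-yn-1-ylmagnesium bromide
Product: 10 rac-hex-1-en-4-yn-3-ol
Conditions: THF, −78 °C; aq. NH4Cl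
Reagents that add atoms: none
Why: 1,2-Addition of an alkynyl Grignard reagent to an enal at low temperature gives the racemic vinyl propynyl carbinol that holds C6, C7 and C5–C4–C15.

Step 5
Reactants: 10 rac-hex-1-en-4-yn-3-ol
Product: 11 (3S)-hex-1-en-4-yn-3-ol
Conditions: Ti(OiPr)4, L-(+)-diisopropyl tartrate, t-BuOOH (0.6 equiv), 4 Å molecular sieves, CH2Cl2, −20 °C
Reagents that add atoms: none
Why: Sharpless kinetic resolution of a secondary allylic alcohol: with L-(+)-tartrate the R enantiomer should be epoxidised at its vinyl group much faster, so the S alcohol, which has the C6 configuration of the target, is recovered and separated from the epoxy alcohol.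

Step 6
Reactants: 11 (3S)-hex-1-en-4-yn-3-ol
Product: 13 (3S,4Z)-5-iodohexa-1,4-dien-3-ol, via cyclic alkenylaluminate 12 (not isolated)
Conditions: Red-Al [NaAlH2(OCH2CH2OCH3)2], THF, 0 °C to rt; EtOAc; then I2, THF, −78 to 0 °C
Reagents that add atoms: iodine, II
Why: Hydroxyl-directed trans-hydroalumination of the propargylic alcohol puts hydride on C5 and aluminium on C4 in a five-membered aluminate, and iodinolysis with retention gives the Z iodide (C6 cis to iodine), which fixes the Z C4=C5 geometry; the vinyl group is not reduced.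

Step 7
Reactants: 7 tert-butyl{2-[(2R,3R)-3-ethynyl-2-methyloxiran-2-yl]ethoxy}dimethylsilane; 13 (3S,4Z)-5-iodohexa-1,4-dien-3-ol
Product: 14 (3S,4Z)-7-[(2R,3R)-3-(2-{[tert-butyl(dimethyl)silyl]oxy}ethyl)-3-methyloxiran-2-yl]-5-methylhepta-1,4-dien-6-yn-3-ol
Conditions: Pd(PPh3)4 (5 mol%), CuI (10 mol%), i-Pr2NH, THF, rt, degassed
Reagents that add atoms: none
Why: Sonogashira coupling joins C3 of the terminal alkynyl oxirane to C4 of the alkenyl iodide with retention of the Z geometry and tolerates the epoxide, the free alcohol and the silyl ether.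

Step 8
Reactants: 14 (3S,4Z)-7-[(2R,3R)-3-(2-{[tert-butyl(dimethyl)silyl]oxy}ethyl)-3-methyloxiran-2-yl]-5-methylhepta-1,4-dien-6-yn-3-ol
Product: 16 (3S,4Z,9R)-11-{[tert-butyl(dimethyl)silyl]oxy}-5,9-dimethylundeca-1,4,6,7-tetraene-3,9-diol with a (P)-configured C6=C7=C8 allene, via bis-silyl ether 15 (not isolated)
Conditions: IPrCuCl, chloro[1,3-bis(2,6-diisopropylphenyl)imidazol-2-ylidene]copper (5 mol%), NaOt-Bu (5 mol%), HSiMe(OMe)2 (3 equiv), toluene, 0 °C; then K2CO3, MeOH, rt
Reagents that add atoms: none
Why: Copper hydride-catalysed SN2′ reduction of a propargyl oxirane: syn hydrocupration places hydride on C3 and copper on C2, anti β-elimination opens the C1–O bond, so the C1 centre is expected to be relayed into a (P)-allene while C10 keeps its oxygen and configuration; the silylated hydroxyls are released by the methanolic carbonate.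

Step 9
Reactants: 16 the (P)-allenic diol
Product: 17 (3S,4Z)-5-[(2R,5R)-5-(2-{[tert-butyl(dimethyl)silyl]oxy}ethyl)-5-methyl-2,5-dihydrofuran-2-yl]hexa-1,4-dien-3-ol
Conditions: AuCl3 (2 mol%), THF, rt
Reagents that add atoms: none
Why: Gold-catalysed 5-endo cycloisomerisation of an α-hydroxyallene: the C10 hydroxyl adds to C3 of the activated allene from the side on which C10 sits and protodeauration leaves the C1=C2 alkene, so the axial chirality becomes the C3 centre with C4 cis to C9 on the 2,5-dihydrofuran.

Step 10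
Reactants: 17 the dihydrofuran dienol; 18 2-(bromomethyl)prop-2-enoic acid
Product: 19 (3S,4Z)-5-[(2R,5R)-5-(2-{[tert-butyl(dimethyl)silyl]oxy}ethyl)-5-methyl-2,5-dihydrofuran-2-yl]hexa-1,4-dien-3-yl 2-(bromomethyl)prop-2-enoate
Conditions: N,N′-diisopropylcarbodiimide, DMAP (10 mol%), CH2Cl2, 0 °C
Reagents that add atoms: none
Why: Steglich esterification of the secondary bis-allylic alcohol at low temperature with little DMAP, so that acyl transfer outruns SN2′ attack on the bromomethyl acrylate; C6 is not touched.

Step 11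
Reactants: 19 the 2-(bromomethyl)acrylate
Product: 20 (5R)-3-(bromomethyl)-5-{(1Z)-2-[(2R,5R)-5-(2-{[tert-butyl(dimethyl)silyl]oxy}ethyl)-5-methyl-2,5-dihydrofuran-2-yl]prop-1-en-1-yl}furan-2(5H)-one
Conditions: second-generation Grubbs catalyst (10 mol%), toluene (5 mM), 80 °C, argon sparge
Reagents that add atoms: none
Why: Ring-closing metathesis of an allyl 2-substituted acrylate: the carbene loads at the only monosubstituted alkene (C7 vinyl) and closes on the acrylate to the trisubstituted C7=C11 butenolide alkene, an irreversible exit under ethylene removal, whereas any opening of the hindered dihydrofuran alkene can revert.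

Step 12
Reactants: 20 the silyl-protected bromomethyl butenolide
Product: 21 (5R)-3-(bromomethyl)-5-{(1Z)-2-[(2R,5R)-5-(2-hydroxyethyl)-5-methyl-2,5-dihydrofuran-2-yl]prop-1-en-1-yl}furan-2(5H)-one
Conditions: aq. HF (48%), MeCN, 0 °C
Reagents that add atoms: none
Why: Acidic fluoride cleavage of the primary TBS ether in a medium free of nucleophilic amines, which would be alkylated by the allylic bromide; the ethers and the butenolide should be stable to dilute HF at 0 °C.

Step 13
Reactants: 21 the bromomethyl butenolide alcohol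
Product: 22 (5R)-5-{(1Z)-2-[(2R,5R)-5-(2-hydroxyethyl)-5-methyl-2,5-dihydrofuran-2-yl]prop-1-en-1-yl}-3-[(tributylstannyl)methyl]furan-2(5H)-one
Conditions: Pd2(dba)3 (2.5 mol%), (Bu3Sn)2 (1.2 equiv), THF, rt
Reagents that add atoms: hexabutylditin, CCCC[Sn](CCCC)(CCCC)[Sn](CCCC)(CCCC)CCCC
Why: Palladium-catalysed stannylation of an allylic bromide with a distannane: oxidative addition gives the π-allyl complex, and transmetalation and reductive elimination at the primary terminus C13 should give the conjugated, thermodynamically preferred allylstannane.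

Step 14
Reactants: 22 the stannylmethyl butenolide alcohol
Product: 23 [(2R,5R)-2-methyl-5-{(1Z)-1-[(2R)-5-oxo-4-[(tributylstannyl)methyl]-2,5-dihydrofuran-2-yl]prop-1-en-2-yl}-2,5-dihydrofuran-2-yl]acetaldehyde (stannylmethyl butenolide aldehyde, C3–H series)
Conditions: Dess–Martin periodinane, NaHCO3, CH2Cl2, 0 °C; used at once
Reagents that add atoms: none
Why: Dess–Martin oxidation under bicarbonate buffer converts the primary alcohol into the C8 aldehyde without base or strong acid, which protects the allylstannane, the C6–H of the butenolide and the β-alkoxy aldehyde.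

Step 15
Reactants: 23 the stannylmethyl butenolide aldehyde
Product: 24 (1Z,3R,4Z,6R,7R,8R,10R)-3,10-epoxy-8-hydroxygermacra-1,4,11(13)-trien-12,6-olide (3-deoxy tricyclic C8 alcohol)
Conditions: BF3·OEt2 (2 equiv), CH2Cl2, −78 °C, 23 added slowly to a final 1 mM; aq. NaHCO3
Reagents that add atoms: none
Why: BF3 activates the C8 aldehyde and the C7=C11 π bond of the 3-(stannylmethyl)butenolide attacks the carbonyl carbon through C7 in an open, antiperiplanar SE2′ transition state; loss of the tributyltin group from C13 shifts the double bond to C11=C13, so the α-methylene lactone is unveiled in the same event. The closest known reaction type is the Lewis-acid-promoted intramolecular addition of allylstannanes, 2-(stannylmethyl)acrylate types included, to aldehydes for medium and large rings. The ten-membered carbocycle closes in a 10-exo-trig mode on the carbonyl carbon and, through the ether bridge, the nine-membered oxacycle closes 9-exo-trig with the same bond. C7 is controlled by the C6 centre, because a ring that spans C5 and C8 is least strained when C8 adds trans to C5 on the lactone; C8 is controlled by the open transition state, in which C9 lies anti to the C7–C6 bond so that O8 ends syn to C6 (a closed chair from this E-type allyl unit would give the epimer). The step needs γ-attack over α-attack, cyclisation over oligomerisation and survival of the doubly allylic ether: the first is inherent to SE2′ reactions of allylstannanes, the second is served by high dilution and by the Z C4=C5 alkene and the cis-2,5-dihydrofuran that fold C7 toward C8, the third by keeping C3 at the C–H level and working at −78 °C.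

Step 16
Reactants: 25 (2E)-but-2-enal (crotonaldehyde)
Product: 26 (2Z)-2-iodobut-2-enal
Conditions: I2, K2CO3, DMAP (20 mol%), THF–H2O, rt
Reagents that add atoms: iodine, II
Why: DMAP-catalysed α-iodination of an enal (conjugate addition of the amine, iodination of the enolate, elimination) keeps methyl trans to the formyl group and so gives the Z iodide.

Step 17
Reactants: 26 (2Z)-2-iodobut-2-enal
Product: 27 (2Z)-2-iodobut-2-en-1-ol
Conditions: NaBH4, MeOH, 0 °C
Reagents that add atoms: none
Why: Borohydride 1,2-reduction of the α-iodo enal gives the allylic alcohol without touching the alkenyl iodide or its geometry.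

Step 18
Reactants: 27 (2Z)-2-iodobut-2-en-1-ol
Product: 29 (2Z)-2-(hydroxymethyl)but-2-enoic acid, via dilithio alkoxide 28 (not isolated)
Conditions: t-BuLi (3.1 equiv), Et2O, −78 °C; CO2; aq. HCl
Reagents that add atoms: carbon dioxide, O=C=O
Why: Deprotonation and iodine–lithium exchange with tert-butyllithium give a configurationally stable alkenyllithium alkoxide that is carboxylated with retention, so the carboxyl group ends cis to the methyl group as in the Z side chain.

Step 19
Reactants: 29 (2Z)-2-(hydroxymethyl)but-2-enoic acid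
Product: 30 (2Z)-2-[(acetyloxy)methyl]but-2-enoic acid
Conditions: Ac2O, pyridine, CH2Cl2, 0 °C to rt; aq. work-up
Reagents that add atoms: acetic anhydride, CC(=O)OC(C)=O
Why: Acetylation of the primary allylic alcohol with acetic anhydride and pyridine; any mixed anhydride of the acid is hydrolysed in the aqueous work-up and the Z geometry is not at risk without a nucleophilic catalyst.

Step 20
Reactants: 24 the 3-deoxy tricyclic C8 alcohol; 30 (2Z)-2-[(acetyloxy)methyl]but-2-enoic acid
Product: 32 (1Z,3R,4Z,6R,7R,8R,10R)-8-{[(2Z)-2-(acetoxymethyl)but-2-enoyl]oxy}-3,10-epoxygermacra-1,4,11(13)-trien-12,6-olide (3-deoxy ester), via mixed anhydride 31 (not isolated)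
Conditions: 30, 2,4,6-trichlorobenzoyl chloride, Et3N, toluene, rt; then 24, DMAP, toluene, rt
Reagents that add atoms: none
Why: Yamaguchi esterification through the 2,4,6-trichlorobenzoyl mixed anhydride acylates the hindered C8 hydroxyl with retention at C8 and is the usual way to attach angelate-type acids without Z to E isomerisation.

Step 21
Reactants: 32 the 3-deoxy ester
Product: 33 CNP0256971.1, (1Z,3R,4Z,6R,7R,8R,10R)-8-{[(2Z)-2-(acetoxymethyl)but-2-enoyl]oxy}-3,10-epoxy-3-hydroxygermacra-1,4,11(13)-trien-12,6-olide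
Conditions: DDQ (1.5 equiv), CH2Cl2–pH 7 aqueous buffer (10:1), 0 °C to rt
Reagents that add atoms: water, O
Why: DDQ oxidation of an allylic ether: hydride abstraction from the doubly allylic, oxygen-bearing C3–H gives an oxocarbenium ion that water captures at C3, and the bridged ring system leaves only the outward position for the hydroxyl, so the hemiketal should form with the C3 configuration of the target.

Compound list
1 | tert-butyl(but-3-yn-1-yloxy)dimethylsilane | C#CCCO[Si](C)(C)C(C)(C)C | starting material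
2 | [(1E)-4-{[tert-butyl(dimethyl)silyl]oxy}-2-methylbut-1-en-1-yl]dimethylalumane | C[Al](C)/C=C(\C)CCO[Si](C)(C)C(C)(C)C | intermediate (not isolated)
3 | tert-butyl{[(3E)-4-iodo-3-methylbut-3-en-1-yl]oxy}dimethylsilane | I/C=C(\C)CCO[Si](C)(C)C(C)(C)C | intermediate
4 | ethynylmagnesium bromide | C#C[Mg]Br | starting material
5 | ethynylzinc bromide | C#C[Zn]Br | intermediate (not isolated)
6 | tert-butyldimethyl{[(3E)-3-methylhex-3-en-5-yn-1-yl]oxy}silane | C#C/C=C(\C)CCO[Si](C)(C)C(C)(C)C | intermediate
7 | tert-butyl{2-[(2R,3R)-3-ethynyl-2-methyloxiran-2-yl]ethoxy}dimethylsilane | C#C[C@H]1O[C@]1(C)CCO[Si](C)(C)C(C)(C)C | intermediate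
8 | prop-2-enal (acrolein) | C=CC=O | starting material
9 | prop-1-yn-1-ylmagnesium bromide | CC#C[Mg]Br | starting material
10 | rac-hex-1-en-4-yn-3-ol | C=CC(O)C#CC | intermediate
11 | (3S)-hex-1-en-4-yn-3-ol | C=C[C@H](O)C#CC | intermediate
12 | sodium cyclic alkenylaluminate of 11 (five-membered O–C6–C5=C4–Al ring, two 2-methoxyethoxy groups on aluminium) | [Na+].C=C[C@H]1C=C(C)[Al-](OCCOC)(OCCOC)O1 | intermediate (not isolated)
13 | (3S,4Z)-5-iodohexa-1,4-dien-3-ol | C=C[C@H](O)/C=C(/C)I | intermediate
14 | (3S,4Z)-7-[(2R,3R)-3-(2-{[tert-butyl(dimethyl)silyl]oxy}ethyl)-3-methyloxiran-2-yl]-5-methylhepta-1,4-dien-6-yn-3-ol | C=C[C@H](O)/C=C(/C)C#C[C@H]1O[C@]1(C)CCO[Si](C)(C)C(C)(C)C | intermediate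
15 | 3,9-bis-O-[dimethoxy(methyl)silyl] ether of 16 | C=C[C@H](O[Si](C)(OC)OC)/C=C(/C)C([H])=[C@@]=C([H])[C@](C)(O[Si](C)(OC)OC)CCO[Si](C)(C)C(C)(C)C | intermediate (not isolated)
16 | (3S,4Z,9R)-11-{[tert-butyl(dimethyl)silyl]oxy}-5,9-dimethylundeca-1,4,6,7-tetraene-3,9-diol, (P)-configured C6=C7=C8 allene | C=C[C@H](O)/C=C(/C)C([H])=[C@@]=C([H])[C@](C)(O)CCO[Si](C)(C)C(C)(C)C | intermediate
17 | (3S,4Z)-5-[(2R,5R)-5-(2-{[tert-butyl(dimethyl)silyl]oxy}ethyl)-5-methyl-2,5-dihydrofuran-2-yl]hexa-1,4-dien-3-ol | C=C[C@H](O)/C=C(/C)[C@H]1C=C[C@@](C)(CCO[Si](C)(C)C(C)(C)C)O1 | intermediate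
18 | 2-(bromomethyl)prop-2-enoic acid | C=C(CBr)C(O)=O | starting material
19 | (3S,4Z)-5-[(2R,5R)-5-(2-{[tert-butyl(dimethyl)silyl]oxy}ethyl)-5-methyl-2,5-dihydrofuran-2-yl]hexa-1,4-dien-3-yl 2-(bromomethyl)prop-2-enoate | C=C[C@H](OC(=O)C(=C)CBr)/C=C(/C)[C@H]1C=C[C@@](C)(CCO[Si](C)(C)C(C)(C)C)O1 | intermediate
20 | (5R)-3-(bromomethyl)-5-{(1Z)-2-[(2R,5R)-5-(2-{[tert-butyl(dimethyl)silyl]oxy}ethyl)-5-methyl-2,5-dihydrofuran-2-yl]prop-1-en-1-yl}furan-2(5H)-one | BrCC1=C[C@@H](/C=C(/C)[C@H]2C=C[C@@](C)(CCO[Si](C)(C)C(C)(C)C)O2)OC1=O | intermediate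
21 | (5R)-3-(bromomethyl)-5-{(1Z)-2-[(2R,5R)-5-(2-hydroxyethyl)-5-methyl-2,5-dihydrofuran-2-yl]prop-1-en-1-yl}furan-2(5H)-one | BrCC1=C[C@@H](/C=C(/C)[C@H]2C=C[C@@](C)(CCO)O2)OC1=O | intermediate
22 | (5R)-5-{(1Z)-2-[(2R,5R)-5-(2-hydroxyethyl)-5-methyl-2,5-dihydrofuran-2-yl]prop-1-en-1-yl}-3-[(tributylstannyl)methyl]furan-2(5H)-one | CCCC[Sn](CCCC)(CCCC)CC1=C[C@@H](/C=C(/C)[C@H]2C=C[C@@](C)(CCO)O2)OC1=O | intermediate
23 | [(2R,5R)-2-methyl-5-{(1Z)-1-[(2R)-5-oxo-4-[(tributylstannyl)methyl]-2,5-dihydrofuran-2-yl]prop-1-en-2-yl}-2,5-dihydrofuran-2-yl]acetaldehyde | CCCC[Sn](CCCC)(CCCC)CC1=C[C@@H](/C=C(/C)[C@H]2C=C[C@@](C)(CC=O)O2)OC1=O | intermediate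
24 | (1Z,3R,4Z,6R,7R,8R,10R)-3,10-epoxy-8-hydroxygermacra-1,4,11(13)-trien-12,6-olide | C=C1C(=O)O[C@@H]2/C=C(/C)[C@H]3C=C[C@@](C)(C[C@@H](O)[C@@H]12)O3 | intermediate
25 | (2E)-but-2-enal (crotonaldehyde) | C/C=C/C=O | starting material
26 | (2Z)-2-iodobut-2-enal | C/C=C(\I)C=O | intermediate
27 | (2Z)-2-iodobut-2-en-1-ol | C/C=C(\I)CO | intermediate
28 | lithium (2E)-2-lithiobut-2-en-1-olate | C/C=C(\[Li])CO[Li] | intermediate (not isolated)
29 | (2Z)-2-(hydroxymethyl)but-2-enoic acid | C/C=C(/CO)C(O)=O | intermediate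
30 | (2Z)-2-[(acetyloxy)methyl]but-2-enoic acid | C/C=C(/COC(C)=O)C(O)=O | intermediate
31 | (2Z)-2-[(acetyloxy)methyl]but-2-enoic 2,4,6-trichlorobenzoic anhydride | C/C=C(/COC(C)=O)C(=O)OC(=O)c1c(Cl)cc(Cl)cc1Cl | intermediate (not isolated)
32 | (1Z,3R,4Z,6R,7R,8R,10R)-8-{[(2Z)-2-(acetoxymethyl)but-2-enoyl]oxy}-3,10-epoxygermacra-1,4,11(13)-trien-12,6-olide | C=C1C(=O)O[C@@H]2/C=C(/C)[C@H]3C=C[C@@](C)(C[C@@H](OC(=O)/C(=C\C)COC(C)=O)[C@@H]12)O3 | intermediate
33 | CNP0256971.1, (1Z,3R,4Z,6R,7R,8R,10R)-8-{[(2Z)-2-(acetoxymethyl)but-2-enoyl]oxy}-3,10-epoxy-3-hydroxygermacra-1,4,11(13)-trien-12,6-olide | C=C1C(=O)O[C@@H]2/C=C(/C)[C@@]3(O)C=C[C@@](C)(C[C@@H](OC(=O)/C(=C\C)COC(C)=O)[C@@H]12)O3 | target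

Total step count: 21. Longest linear sequence: 14 steps (steps 1–3, 7–15, 20 and 21).

Steps most likely to fail

Step 15. The aldehyde may add intermolecularly (oligomerisation), the stannane may be lost by protodestannylation, BF3 may ionise the doubly allylic ether, or the ring may close to the C8 epimer. The fallback keeps the C7–C8 bond but changes the organometallic and the stereochemical logic. It sets out from 21: Dess–Martin oxidation gives the bromomethyl butenolide aldehyde F1. CrCl2 in THF at high dilution (intramolecular Nozaki–Hiyama-type Barbier allylation through a closed chair) should then give the C8-epimeric tricyclic alcohol F2. Mitsunobu esterification of F2 with acid 30 (PPh3, diisopropyl azodicarboxylate) inverts C8 and comes back to the route at 32.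

Step 21. Hydride abstraction may be slow or occur at other allylic positions, the cation may be captured at C1 or C5, and the product may be oxidised further. The fallback replaces hydride abstraction by radical C–H peroxidation and sets out from 32: Rh2(cap)4 (dirhodium tetracaprolactamate) with tert-butyl hydroperoxide should give the C3 tert-butylperoxy ketal F3, and ketal exchange with pyridinium p-toluenesulfonate in aqueous THF releases the hemiketal, which comes back to the route at 33.

Step 9. Reversible ionisation of the doubly allylic C3–O bond by the gold Lewis acid may erode the axis-to-centre transfer, and the vinylallene may cyclise through carbon instead of oxygen. The fallback uses a kinetic, irreversible electrophilic cyclisation and sets out from 16: N-iodosuccinimide in CH2Cl2 at 0 °C should give the 3-iodo-2,5-dihydrofuran F4 by anti iodoetherification with the same stereochemical relay, and hydrodeiodination with Pd(PPh3)4 and Bu3SnH comes back to the route at 17.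

Further compounds
F1 | step 15 | [(2R,5R)-5-{(1Z)-1-[(2R)-4-(bromomethyl)-5-oxo-2,5-dihydrofuran-2-yl]prop-1-en-2-yl}-2-methyl-2,5-dihydrofuran-2-yl]acetaldehyde | BrCC1=C[C@@H](/C=C(/C)[C@H]2C=C[C@@](C)(CC=O)O2)OC1=O
F2 | step 15 | (1Z,3R,4Z,6R,7R,8S,10R)-3,10-epoxy-8-hydroxygermacra-1,4,11(13)-trien-12,6-olide (C8 epimer of 24) | C=C1C(=O)O[C@@H]2/C=C(/C)[C@H]3C=C[C@@](C)(C[C@H](O)[C@@H]12)O3
F3 | step 21 | C3 tert-butylperoxy ketal of 33 (tert-butylperoxy in place of the C3 hydroxyl) | C=C1C(=O)O[C@@H]2/C=C(/C)[C@@]3(OOC(C)(C)C)C=C[C@@](C)(C[C@@H](OC(=O)/C(=C\C)COC(C)=O)[C@@H]12)O3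
F4 | step 9 | (3S,4Z)-5-[(2S,5R)-5-(2-{[tert-butyl(dimethyl)silyl]oxy}ethyl)-3-iodo-5-methyl-2,5-dihydrofuran-2-yl]hexa-1,4-dien-3-ol | C=C[C@H](O)/C=C(/C)[C@H]1C(I)=C[C@@](C)(CCO[Si](C)(C)C(C)(C)C)O1
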